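I watched the reagent.

common to all: substrate 0.25 M

| flask | reagent | remark | time |
|---|---|---|---|
| ochre | 0.29 M | run made earlier |  |
| violet | 0.42 M | run made earlier |  |
| beta | 0.380 M |  | 5.0 min |
| gamma | 0.490 M |  | 5.0 min |

| run | time / min | substrate / % | tris adduct / % | single product / % | bis adduct / % |
|---|---|---|---|---|---|
| ochre | 0.200 | 96.8 | 0 | 2.5 | 0.8 |
| ochre | 0.500 | 92.3 | 0.1 | 4.9 | 0 |
| ochre | 1.00 | 87.1 | 0 | 13.1 | 1.7 |
| ochre | 2.50 | 74.4 | 0 | 22.6 | 0 |
| violet | 0.333 | 93.5 | 0 | 7.1 | 0 |
| violet | 0.833 | 85.4 | 1.6 | 14.5 | 0.4 |
| violet | 1.50 | 76.0 | 0 | 23.2 | 0 |
| violet | 2.50 | 68.3 | 0 | 31.4 | 0 |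

(readings scatter by 1 percentage point)

- which of these there is most of at the end, counted by the substrate in it, beta (substrate / bis adduct / tris adduct / single product)
- which of these there is most of at the end, counted by the substrate in it, gamma (substrate / bis adduct / tris adduct / single product)
- how much there is at the end of the one of these that leads, in percent of the substrate charged: beta
- how much there is at the end of the one of these that leads, in percent of the substrate charged: gamma

- candidate steps: substrate + reagent -> single product + by-product; reagent + single product -> bis adduct + by-product; reagent + bis adduct -> tris adduct + by-product; reagent + tris adduct -> tetra adduct + by-product; bis adduct + by-product -> side product; reagent <-> dormant form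

The listed step that consumes substrate also takes reagent, so I took the substrate's loss as first order in free reagent and pseudo-first-order in substrate while free reagent held steady. From this I reckoned one number: the natural log of charged over remaining substrate, divided by reagent charge and time. In the violet run this read 0.451 M⁻¹ min⁻¹ at 0.833 min, then 0.363 M⁻¹ min⁻¹ at 2.50 min, and this later reading is the charge constant that I carried forward.

Those two readings did not seem to go together. By its last reading, violet's substrate had taken 18.9% of the reagent charge, which averages 9.45% over the run, yet the constant had fallen by 19.5%. But the constant divides by the charge, while the rate follows free reagent. Its fall, about twice the average take, suggested that reagent was leaving solution by another route as well, though these are readings with scatter.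

Carrying violet's constant over, I reckoned 50.2% substrate for beta and 41.1% for gamma, both low if the constant kept falling. The forecast, which noted that “some reagent is probably going dormant”, stood higher on substrate: substrate leading beta at 56%, and single product leading gamma at 50%.

Beta gave substrate at 52.5% and gamma gave single product at 51.6%, so the forecast's leaders stood. At 2.50 min, beta had 52.3% of its reagent free and 0.100 M of dormant form, with 68.9% of its substrate left. Over the full time the charge constant came to 0.339 M⁻¹ min⁻¹ in beta and 0.342 M⁻¹ min⁻¹ in gamma, lower than violet's.

    substrate + reagent → single product + by-product (k = 0.0100 M⁻¹ s⁻¹)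
    reagent + single product → bis adduct + by-product (k = 0.00200 M⁻¹ s⁻¹)
    reagent + bis adduct → tris adduct + by-product (k = 0.0160 M⁻¹ s⁻¹)
    reagent + tris adduct → tetra adduct + by-product (k = 0.0120 M⁻¹ s⁻¹)
    bis adduct + by-product → side product (k = 0.00870 M⁻¹ s⁻¹)
    reagent ⇌ dormant form (K = 0.480, k = 0.00960 s⁻¹)

For a neighbouring flask, like gamma but with 0.20 M of reagent, gamma's constant gave 71.1% substrate. The computed flask held 71.7%, with substrate leading.

The readings are calculated for substances that don't exist; scatter was added.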